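## Structural features

The target is a germacrane-type bicycle. Ring A is the ten-membered carbocycle C1–C10. Ring B is an α-methylene-γ-butyrolactone (C7, C11, C12, O, C8; C13 is the exocyclic methylene) trans-fused across C7–C8. C14 is the methyl on C10 and C15 the methyl on C4.

Ring A holds a C2 ketone conjugated with the Z trisubstituted C1=C10 bond and five contiguous stereocentres: C4 (S, methyl), C5 (R, acyloxy), C6 (R, hydroxyl), C7 (R, C11) and C8 (R, lactone oxygen). Each neighbouring pair of these substituents is trans on the ring.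

O5 carries (2R,3S)-2,3-dimethyloxirane-2-carboxylate, a glycidic ester with cis methyl groups and a quaternary α-carbon.

Fragile points:
- the methylene lactone (Michael acceptor);
- the epoxy ester (acid and Lewis acid);
- the free C6 hydroxyl, which can take over the ester or the lactone;
- the C2 ketone, whose C3 hydrogens are more acidic than those of the lactone;
- O8, which is δ to the C2 carbonyl through the enone and can be lost from an extended enolate.

The real difficulty is the medium ring with five adjacent centres, and telling O5 from O6 at the end.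

The key step uses the fact that C2 and C7 face each other across ring A. A C2–C7 bond would turn C2, C1, C10, C9, C8, C7 into a cyclohexene ring with C3=C4 and C6=C5 as two alkenyl arms. The reverse [3,3] shift therefore builds ring A from a six-membered ring, makes C4–C5, and hands on the cyclohexene bond as the Z C1=C10 enone.

## Logic of the disconnections

36 is cut at the C5–O acyl bond into 30 and 34. The epoxy ester is the most sensitive group and goes on last. This removes two stereocentres and a five-carbon unit. The forward step must acylate O5 of 30 in preference to O6 without acyl or lactone migration.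

30 is cut at the C5–O and C6–O bonds to 29. A trans diol on the ring is the syn adduct of an E olefin, so two stereocentres are traded for one double bond. The forward step must pick the isolated C5=C6 bond over the enone and the methylene lactone, and add to its outer face.

29 is opened at the lactone C12–O8 bond to 27 (via 28), and the C11=C13 bond of 27 is traced to the selenide 25. The methylene is thus carried in masked form and no lactone enolate is ever needed beside the C2 ketone. The forward steps need a neutral oxidation–elimination and a mild cleavage of the O8 acetal.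

25 is cut at C7–C11, with the C5–O bond restored and the olefin moved back to C6=C7, to give 19 and 23. This retro-Claisen lets the C5 centre created in the key step set C7 and places the olefin where the diol is needed. The forward step demands a suprafacial chair with C4 pseudo-equatorial, at a temperature below the Cope rearrangement of the C1=C10/C6=C7 diene.

19 goes back to 18 by putting the p-methoxybenzyl group on O5. O5 must be freed while O8 stays masked, so the two groups are orthogonal.

18 is cut by the retro-oxy-Cope: C2–C7 is formed and C4–C5 is broken, giving 15. The ten-membered ring becomes a cyclohexene, and C4 and C5 become the geometries of two E olefins. The forward step demands a chair transition state and the trans arrangement of the two arms and O8.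

15 is cut at C2–C3 into 11 and 12. The forward step is a 1,2-addition that must not enolize 11 (loss of O8 would aromatize the ring) and should occur anti to the C7 arm.

11 goes back through 10 to 9 (ketone to protected carbinol). The enol ether C5–O bond of 9 is cut to the vinyl iodide 8 and 4-methoxybenzyl alcohol, because a stereoretentive C–O coupling fixes the E geometry.

8 goes back through 7 to 6 (exchange of the O8 group), and the C5=C6 bond of 6 is cut to the aldehyde 5. The forward olefination must be E-selective and non-basic.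

5 is cut at C2–C7 and C8–C9 into 2 and 4. One cycloaddition gives the ring, the C1=C10 bond in place, and the trans C7/C8 pair from the E dienophile. It demands "ortho" regiochemistry and catalyst control of the enal face. 2 comes from 1 by silyl dienol ether formation; 4 comes from 3 by O-acylation.

34 goes back to 33 (oxidation level), 33 to 32 (both epoxide C–O bonds, by asymmetric epoxidation), and 32 to 31 (reduction). The forward epoxidation must give the (2S,3S) alcohol.

23 is cut at its three C–O bonds to 21, and 21 at its C–Se bond to 20.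

## Other disconnections considered

Alternative 1: The cut is C7–C8 together with the lactone C12–O8 bond. In the forward step the open-chain bromo-ester aldehyde A2 is treated with CrCl2 (divalent chromium). The allylchromium adds through C7 to the C8 aldehyde and the alkoxide closes the lactone, giving A1.
- In favour: one step closes both rings and delivers the C11=C13 methylene lactone with no enolate chemistry near C2. O5 and O6 arrive with different protecting groups, so the final acylation at O5 is unambiguous. On both of these points this plan is better than the chosen one.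
- Against: A2 needs C2, C4, C5, C6 and the Z C1=C10 olefin built on an open chain. The closure is an end-to-end macrocyclization under high dilution. C7 and C8 are both created in the ring-closing event, with only the conformation of the forming ring to choose among four diastereomers.
- Comparison: structurally the chosen plan keeps all stereocentres of its precursor on a six-membered ring; mechanistically a concerted chair [3,3] shift is more predictable than a macrocyclic allylmetal addition. Step economy is about equal: the endgame from A1 is shorter, but the assembly of A2 is longer.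

Alternative 2: The cut is C5–C6. In the forward step the lactone dialdehyde A4 is coupled by low-valent titanium (TiCl3(DME)1.5 with zinc–copper couple) to the diol A3.
- In favour: ring A and both carbinol centres form at once, A4 has few stereocentres, and no hot sigmatropic step is needed. In convergence it is the equal of the chosen plan.
- Against: C5 and C6 are set in a macrocyclic pinacol coupling, where the threo/erythro ratio and the face relative to C4 and C7 are hard to steer. The two aldehydes are α to C4 and C7 and can epimerize or, at C6, eliminate the lactone oxygen. Over-reduction to the olefin is possible. A3 still needs C2 oxidation, methylenation of the lactone beside a ketone and a free diol, and the same O5/O6 differentiation.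
- Comparison: the chosen plan makes the same diol by syn addition to an olefin of fixed geometry, which is the more reliable mechanism, and it needs fewer steps after ring formation.

Alternative 3: The cut is C3–C4. In the forward step Pd(PPh3)4 (zerovalent palladium) ionizes the allylic carbonate A6 and the C3 β-keto ester enolate attacks C4 of the π-allyl to give A5.
- In favour: the step is catalytic, neutral and mild, and macrocyclic allylic alkylations tolerate moderate concentrations; here it is better than the chosen plan. A5 contains the same E C5=C6 olefin flanked by C4 and C7 that the chosen plan uses for the diol, so the downstream stereochemical logic is equal.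
- Against: the enolate may attack C6 instead of C4 (eight- instead of ten-membered ring). C4 depends on the carbonate configuration and on π-allyl isomerization. The C3 ester must be removed later under forcing conditions, and the methylene must still be added with the ketone present.
- Comparison: the chosen plan sets C4 by a chair transition state from a six-ring precursor, and needs no decarboxylation or lactone enolate; Alternative 3 is longer after its key step.

Key step: step 11

Assumption: atoms are numbered C1–C15 as defined under Structural features; compounds 25–30 and 36 are described with these locants.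

Assumption: the (S)-configured oxazaborolidinium catalyst of step 3 is taken to expose the enal face that leads to (1R,5R,6S)-5; if the facial sense is the opposite, its (R) antipode is used.

Step 1
Reactants: 1 3-methylbut-2-enal
Product: 2 (E)-tert-butyldimethyl[(3-methylbuta-1,3-dien-1-yl)oxy]silane
Conditions: t-BuMe2SiOTf, Et3N, Et2O, 0 °C → rt
Reagents that add atoms: tert-butyldimethylsilyl trifluoromethanesulfonate, CC(C)(C)[Si](C)(C)OS(=O)(=O)C(F)(F)F
Why: O-silylation of the enal and γ-deprotonation (silyl dienol ether formation) should give the 1-silyloxy diene; the s-trans enal leads to the E enol ether.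

Step 2
Reactants: 3 tetrabutylammonium (E)-3-oxoprop-1-en-1-olate
Product: 4 (E)-3-oxoprop-1-en-1-yl benzoate
Conditions: PhCOCl, CH2Cl2, 0 °C
Reagents that add atoms: benzoyl chloride, O=C(Cl)c1ccccc1
Why: O-acylation of the delocalized malonaldehyde enolate should give the trans enol ester, a β-acyloxy enal that serves as the C7–C8 unit with O8 in place.

Step 3
Reactants: 2 (E)-tert-butyldimethyl[(3-methylbuta-1,3-dien-1-yl)oxy]silane; 4 (E)-3-oxoprop-1-en-1-yl benzoate
Product: 5 (1R,5R,6S)-5-[(tert-butyldimethylsilyl)oxy]-6-formyl-3-methylcyclohex-3-en-1-yl benzoate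
Conditions: (S)-1-(2-methylphenyl)-3,3-diphenyltetrahydro-1H,3H-pyrrolo[1,2-c][1,3,2]oxazaborole (20 mol %), HNTf2 (17 mol %), CH2Cl2, −78 °C
Reagents that add atoms: none
Why: Catalytic enantioselective Diels–Alder reaction: the boron Lewis acid binds the formyl group, C9 of the diene (largest HOMO coefficient, reinforced by the methyl group) bonds to the benzoyloxy-bearing β-carbon and C2 to the α-carbon, giving the "ortho" adduct. The E geometry of 4 becomes the trans C7/C8 relationship and the catalyst selects the enal face that sets C7 (S) and C8 (R); the endo/exo ratio only concerns C2, which is oxidized later.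

Step 4
Reactants: 5 (1R,5R,6S)-5-[(tert-butyldimethylsilyl)oxy]-6-formyl-3-methylcyclohex-3-en-1-yl benzoate
Product: 6 (1R,5R,6S)-5-[(tert-butyldimethylsilyl)oxy]-6-[(E)-2-iodoethenyl]-3-methylcyclohex-3-en-1-yl benzoate
Conditions: CrCl2, CHI3, THF/1,4-dioxane, 0 °C → rt
Reagents that add atoms: iodoform, IC(I)I
Why: Takai olefination: the geminal dichromium species adds to the aldehyde and eliminates to the E vinyl iodide. The non-basic medium should spare the β-benzoyloxy aldehyde from elimination and C7 from epimerization.

Step 5
Reactants: 6 (1R,5R,6S)-5-[(tert-butyldimethylsilyl)oxy]-6-[(E)-2-iodoethenyl]-3-methylcyclohex-3-en-1-yl benzoate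
Product: 7 (1R,5R,6S)-5-[(tert-butyldimethylsilyl)oxy]-6-[(E)-2-iodoethenyl]-3-methylcyclohex-3-en-1-ol
Conditions: K2CO3 (cat.), MeOH, 0 °C → rt
Reagents that add atoms: none
Why: Base-catalysed transesterification frees O8; the secondary allylic silyl ether and the vinyl iodide should be inert under these conditions.

Step 6
Reactants: 7 (1R,5R,6S)-5-[(tert-butyldimethylsilyl)oxy]-6-[(E)-2-iodoethenyl]-3-methylcyclohex-3-en-1-ol
Product: 8 tert-butyl{[(1R,5R,6S)-6-[(E)-2-iodoethenyl]-5-(methoxymethoxy)-3-methylcyclohex-2-en-1-yl]oxy}dimethylsilane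
Conditions: MeOCH2Cl, i-Pr2NEt, CH2Cl2, 0 °C → rt
Reagents that add atoms: chloromethyl methyl ether, COCCl
Why: O-alkylation with the chloromethyl ether; the MOM acetal is chosen for O8 because it survives base, fluoride, organometallics and DDQ and cannot migrate to the later C2 alkoxide.

Step 7
Reactants: 8 tert-butyl{[(1R,5R,6S)-6-[(E)-2-iodoethenyl]-5-(methoxymethoxy)-3-methylcyclohex-2-en-1-yl]oxy}dimethylsilane
Product: 9 tert-butyl{[(1R,5R,6S)-5-(methoxymethoxy)-6-{(E)-2-[(4-methoxybenzyl)oxy]ethenyl}-3-methylcyclohex-2-en-1-yl]oxy}dimethylsilane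
Conditions: CuI (10 mol %), 3,4,7,8-tetramethyl-1,10-phenanthroline (20 mol %), Cs2CO3, 4-MeOC6H4CH2OH, PhMe, 80 °C
Reagents that add atoms: 4-methoxybenzyl alcohol, COc1ccc(CO)cc1
Why: Copper-catalysed Ullmann-type C–O coupling of a vinyl iodide with a primary alcohol runs with retention of olefin geometry, so the E enol ether follows from the E iodide. The E iodide should resist dehydroiodination because H and I are cis, and no ketone is present yet.

Step 8
Reactants: 9 tert-butyl{[(1R,5R,6S)-5-(methoxymethoxy)-6-{(E)-2-[(4-methoxybenzyl)oxy]ethenyl}-3-methylcyclohex-2-en-1-yl]oxy}dimethylsilane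
Product: 10 (1R,5R,6R)-5-(methoxymethoxy)-6-{(E)-2-[(4-methoxybenzyl)oxy]ethenyl}-3-methylcyclohex-2-en-1-ol
Conditions: Bu4NF, THF, 0 °C → rt
Reagents that add atoms: none
Why: Fluoride-induced desilylation frees the allylic alcohol without acid, which the enol ether would not tolerate; the CIP label at the ring carbon bearing the arm changes only because of the new priorities.

Step 9
Reactants: 10 (1R,5R,6R)-5-(methoxymethoxy)-6-{(E)-2-[(4-methoxybenzyl)oxy]ethenyl}-3-methylcyclohex-2-en-1-ol
Product: 11 (5R,6S)-5-(methoxymethoxy)-6-{(E)-2-[(4-methoxybenzyl)oxy]ethenyl}-3-methylcyclohex-2-en-1-one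
Conditions: MnO2, CH2Cl2, rt
Reagents that add atoms: none
Why: Allylic oxidation with MnO2 is neutral, which matters because the β-alkoxy enone would aromatize by loss of O8 under base or acid.

Step 10
Reactants: 11 (5R,6S)-5-(methoxymethoxy)-6-{(E)-2-[(4-methoxybenzyl)oxy]ethenyl}-3-methylcyclohex-2-en-1-one; 12 (E)-1-bromoprop-1-ene
Product: 15 (1R,5R,6S)-5-(methoxymethoxy)-6-{(E)-2-[(4-methoxybenzyl)oxy]ethenyl}-3-methyl-1-[(E)-prop-1-enyl]cyclohex-2-en-1-ol, via (E)-prop-1-enyllithium 13 (not isolated), via (E)-prop-1-enylcerium dichloride 14 (not isolated)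
Conditions: 12, t-BuLi (2 equiv), Et2O, −78 °C; CeCl3, THF, −78 °C; then 11; aq NH4Cl
Reagents that add atoms: none
Why: Bromine–lithium exchange with retention, transmetalation to the weakly basic organocerium and 1,2-addition to the enolizable β-alkoxy enone should occur without loss of O8. Attack anti to the equatorial C7 arm places the two alkenyl groups trans and sets C2 (R).

Step 11
Reactants: 15 (1R,5R,6S)-5-(methoxymethoxy)-6-{(E)-2-[(4-methoxybenzyl)oxy]ethenyl}-3-methyl-1-[(E)-prop-1-enyl]cyclohex-2-en-1-ol
Product: 18 (2Z,6E,5R,8R,9S)-8-[(4-methoxybenzyl)oxy]-5-(methoxymethoxy)-3,9-dimethylcyclodeca-2,6-dien-1-one, via potassium alkoxide 16 (not isolated), via potassium enolate 17 (not isolated)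
Conditions: KH, 18-crown-6, THF, 0 °C → rt; AcOH, −78 °C
Reagents that add atoms: none
Why: KH with 18-crown-6 should give the loosely ion-paired alkoxide 16, in which the C2–C7 bond is weakened so that the [3,3] shift (anionic oxy-Cope rearrangement, the known ring expansion of 1,2-dialkenylcycloalkanols to cycloalk-5-enones) runs near room temperature. C4–C5 forms while C2–C7 breaks, so ring A is closed by a concerted four-atom ring expansion of the six-membered ring and not by end-to-end cyclization; the cross-conjugated enolate 17 is then protonated at C3 to give 18. The transition state is a chair fused to the cyclohexene like a trans-decalin, with the C2–C1 and C7–C8 bonds equatorial, which makes the new C6=C7 olefin E, while the Z C1=C10 enone is the untouched cyclohexene bond. C4 (S) is fixed by the E geometry of the propenyl arm (methyl equatorial) and C5 (R) by the E geometry of the enol ether (alkoxy equatorial), both read against C7, whose configuration selects the sense of the chair. The selectivity needed is chair over boat and equatorial over axial C8; the trans-diequatorial arms and the equatorial O8 substituent of 15 secure it. The C2 epimer of 15, if carried along, should reach the same 18 through the chair with the oxido group equatorial. Cold quenching limits equilibration of 17 to the extended dienolate, the species that could expel O8.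

Step 12
Reactants: 18 (2Z,6E,5R,8R,9S)-8-[(4-methoxybenzyl)oxy]-5-(methoxymethoxy)-3,9-dimethylcyclodeca-2,6-dien-1-one
Product: 19 (2Z,6E,5R,8R,9S)-8-hydroxy-5-(methoxymethoxy)-3,9-dimethylcyclodeca-2,6-dien-1-one
Conditions: DDQ, CH2Cl2/pH 7 buffer, 0 °C
Reagents that add atoms: none
Why: Oxidative cleavage of the p-methoxybenzyl ether by DDQ frees O5 alone; the MOM acetal on O8, the enone and the olefin should not react at 0 °C.

Step 13
Reactants: 20 prop-2-enenitrile
Product: 21 3-(phenylselanyl)propanenitrile
Conditions: PhSeH, Et3N (cat.), EtOH, 0 °C → rt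
Reagents that add atoms: benzeneselenol, [SeH]c1ccccc1
Why: Base-catalysed conjugate (Michael) addition of the selenol to acrylonitrile.

Step 14
Reactants: 21 3-(phenylselanyl)propanenitrile
Product: 23 (3,3,3-trimethoxypropyl)(phenyl)selane, via imidate hydrochloride 22 (not isolated)
Conditions: HCl (g), MeOH (1.1 equiv), Et2O, 0 °C; then MeOH, hexane, rt
Reagents that add atoms: methanol, CO
Why: Pinner reaction to the imidate salt, then alcoholysis to the orthoester; the selenide is inert to dry HCl.

Step 15
Reactants: 19 (2Z,6E,5R,8R,9S)-8-hydroxy-5-(methoxymethoxy)-3,9-dimethylcyclodeca-2,6-dien-1-one; 23 (3,3,3-trimethoxypropyl)(phenyl)selane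
Product: 25 methyl 2-[(4S,7S,8R)-ring A with C2 ketone, Z-C1=C10, E-C5=C6 and 8-(methoxymethoxy), attached at C7]-3-(phenylselanyl)propanoate, via ketene acetal 24 (not isolated)
Conditions: 23 (5 equiv), 2,4,6-trimethylbenzoic acid (cat.), PhMe, 110 °C, MeOH distilled off
Reagents that add atoms: none
Why: Johnson–Claisen rearrangement: exchange at the orthoester gives ketene acetal 24, which rearranges suprafacially through a chair with C4 pseudo-equatorial, so the C5 configuration is relayed to C7 and the new C5=C6 bond is E. O5 lies on the outer face of the E olefin in the conformer with H5 eclipsed, so C11 enters on the face that corresponds to C7 of 36 (labelled S here only because of the selenium-bearing branch); C11 forms as a mixture that step 16 erases.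

Step 16
Reactants: 25 methyl 2-[(4S,7S,8R)-ring A with C2 ketone, Z-C1=C10, E-C5=C6 and 8-(methoxymethoxy), attached at C7]-3-(phenylselanyl)propanoate
Product: 27 methyl 2-[(4S,7S,8R)-ring A with C2 ketone, Z-C1=C10, E-C5=C6 and 8-(methoxymethoxy), attached at C7]prop-2-enoate, via selenoxide 26 (not isolated)
Conditions: NaIO4, NaHCO3, THF/H2O, 0 °C → rt
Reagents that add atoms: none
Why: Oxidation to the selenoxide and syn-elimination through the only β-hydrogen (on C11) give the acrylate, so C13 appears without any enolate. Periodate is preferred to peracids to avoid epoxidation of the strained E olefin.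

Step 17
Reactants: 27 methyl 2-[(4S,7S,8R)-ring A with C2 ketone, Z-C1=C10, E-C5=C6 and 8-(methoxymethoxy), attached at C7]prop-2-enoate
Product: 29 (4S,7S,8R)-8,12-olide of ring A with C2 ketone, Z-C1=C10, E-C5=C6 and C11=C13 methylene, via hydroxy ester 28 (not isolated)
Conditions: Me2BBr, CH2Cl2, −78 °C; aq NaHCO3; then pyridinium p-toluenesulfonate, PhMe, 50 °C
Reagents that add atoms: none
Why: Bromoborane cleavage of the MOM acetal at low temperature, then acid-catalysed lactonization (5-exo-trig acyl substitution) of the γ-hydroxy ester should close the trans-fused methylene lactone. No epoxide is present yet and the ketone is not enolized.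

Step 18
Reactants: 29 (4S,7S,8R)-8,12-olide of ring A with C2 ketone, Z-C1=C10, E-C5=C6 and C11=C13 methylene
Product: 30 (4S,5R,6R,7R,8R)-5,6-dihydroxy-8,12-olide of ring A with C2 ketone, Z-C1=C10 and C11=C13 methylene
Conditions: OsO4 (5 mol %), N-methylmorpholine N-oxide, acetone/H2O, 0 °C
Reagents that add atoms: N-methylmorpholine N-oxide, C[N+]1([O-])CCOCC1; water, O
Why: Catalytic OsO4 dihydroxylation: syn addition to the E olefin gives the trans-5,6-diol, and the electron-rich, strained C5=C6 bond should react before the enone and the methylene lactone. Attack on the outer face of the conformer with H4 and H7 eclipsing the double bond (ring bonds C4–C3 and C7–C8 inside) sets C5 (R) and C6 (R).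

Step 19
Reactants: 31 (E)-2-methylbut-2-enoic acid
Product: 32 (E)-2-methylbut-2-en-1-ol
Conditions: LiAlH4, Et2O, 0 °C → rt
Reagents that add atoms: none
Why: Hydride reduction of the acid to the allylic alcohol; the trisubstituted double bond and its E geometry are kept.

Step 20
Reactants: 32 (E)-2-methylbut-2-en-1-ol
Product: 33 [(2S,3S)-2,3-dimethyloxiran-2-yl]methanol
Conditions: Ti(OiPr)4 (10 mol %), diisopropyl L-(+)-tartrate (12 mol %), t-BuOOH, 4 Å MS, CH2Cl2, −20 °C
Reagents that add atoms: tert-butyl hydroperoxide, CC(C)(C)OO
Why: Sharpless asymmetric epoxidation; with the L-(+)-tartrate the (2S,3S) epoxy alcohol is expected, as for other E-2,3-disubstituted allylic alcohols, and the cis methyl groups follow from the E olefin.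

Step 21
Reactants: 33 [(2S,3S)-2,3-dimethyloxiran-2-yl]methanol
Product: 34 (2R,3S)-2,3-dimethyloxirane-2-carboxylic acid
Conditions: RuCl3 (2 mol %), NaIO4, MeCN/EtOAc/H2O, 0 °C → rt
Reagents that add atoms: sodium periodate, [Na+].[O-]I(=O)(=O)=O; water, O
Why: RuO4 oxidation of the primary alcohol to the acid without opening the epoxide; the label at C2 becomes R only because the carboxyl group outranks C3.

Step 22
Reactants: 34 (2R,3S)-2,3-dimethyloxirane-2-carboxylic acid; 30 (4S,5R,6R,7R,8R)-5,6-dihydroxy-8,12-olide of ring A with C2 ketone, Z-C1=C10 and C11=C13 methylene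
Product: 36 CNP0227299.3 (4S,5R,6R,7R,8R)-5-{[(2R,3S)-2,3-dimethyloxirane-2-carbonyl]oxy}-6-hydroxy-8,12-olide of ring A with C2 ketone, Z-C1=C10 and C11=C13 methylene, via mixed anhydride 35 (not isolated)
Conditions: 2,4,6-Cl3C6H2COCl, Et3N, THF, rt; then 30, DMAP, PhMe, 0 °C → rt
Reagents that add atoms: none
Why: Yamaguchi esterification through mixed anhydride 35 and the acylpyridinium; O5 is expected to react before O6, which is flanked by C5 and by the lactone-bearing C7. The mild, non-aqueous conditions should spare the epoxide and limit acyl or lactone migration.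

## Compound list

1 | 3-methylbut-2-enal | CC(C)=CC=O | starting material
2 | (E)-tert-butyldimethyl[(3-methylbuta-1,3-dien-1-yl)oxy]silane | C=C(C)/C=C/O[Si](C)(C)C(C)(C)C | intermediate
3 | tetrabutylammonium (E)-3-oxoprop-1-en-1-olate | O=C/C=C/[O-].CCCC[N+](CCCC)(CCCC)CCCC | starting material
4 | (E)-3-oxoprop-1-en-1-yl benzoate | O=C/C=C/OC(=O)c1ccccc1 | intermediate
5 | (1R,5R,6S)-5-[(tert-butyldimethylsilyl)oxy]-6-formyl-3-methylcyclohex-3-en-1-yl benzoate | [C@@H]1(O[Si](C)(C)C(C)(C)C)C=C(C)C[C@@H](OC(=O)c2ccccc2)[C@@H]1C=O | intermediate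
6 | (1R,5R,6S)-5-[(tert-butyldimethylsilyl)oxy]-6-[(E)-2-iodoethenyl]-3-methylcyclohex-3-en-1-yl benzoate | [C@@H]1(O[Si](C)(C)C(C)(C)C)C=C(C)C[C@@H](OC(=O)c2ccccc2)[C@@H]1/C=C/I | intermediate
7 | (1R,5R,6S)-5-[(tert-butyldimethylsilyl)oxy]-6-[(E)-2-iodoethenyl]-3-methylcyclohex-3-en-1-ol | [C@@H]1(O[Si](C)(C)C(C)(C)C)C=C(C)C[C@@H](O)[C@@H]1/C=C/I | intermediate
8 | tert-butyl{[(1R,5R,6S)-6-[(E)-2-iodoethenyl]-5-(methoxymethoxy)-3-methylcyclohex-2-en-1-yl]oxy}dimethylsilane | [C@@H]1(O[Si](C)(C)C(C)(C)C)C=C(C)C[C@@H](OCOC)[C@@H]1/C=C/I | intermediate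
9 | tert-butyl{[(1R,5R,6S)-5-(methoxymethoxy)-6-{(E)-2-[(4-methoxybenzyl)oxy]ethenyl}-3-methylcyclohex-2-en-1-yl]oxy}dimethylsilane | [C@@H]1(O[Si](C)(C)C(C)(C)C)C=C(C)C[C@@H](OCOC)[C@@H]1/C=C/OCc1ccc(OC)cc1 | intermediate
10 | (1R,5R,6R)-5-(methoxymethoxy)-6-{(E)-2-[(4-methoxybenzyl)oxy]ethenyl}-3-methylcyclohex-2-en-1-ol | [C@@H]1(O)C=C(C)C[C@@H](OCOC)[C@@H]1/C=C/OCc1ccc(OC)cc1 | intermediate
11 | (5R,6S)-5-(methoxymethoxy)-6-{(E)-2-[(4-methoxybenzyl)oxy]ethenyl}-3-methylcyclohex-2-en-1-one | O=C1C=C(C)C[C@@H](OCOC)[C@@H]1/C=C/OCc1ccc(OC)cc1 | intermediate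
12 | (E)-1-bromoprop-1-ene | C/C=C/Br | starting material
13 | (E)-prop-1-enyllithium | C/C=C/[Li] | intermediate
14 | (E)-prop-1-enylcerium dichloride | C/C=C/[Ce](Cl)Cl | intermediate
15 | (1R,5R,6S)-5-(methoxymethoxy)-6-{(E)-2-[(4-methoxybenzyl)oxy]ethenyl}-3-methyl-1-[(E)-prop-1-enyl]cyclohex-2-en-1-ol | C/C=C/[C@@]1(O)C=C(C)C[C@@H](OCOC)[C@@H]1/C=C/OCc1ccc(OC)cc1 | intermediate
16 | potassium alkoxide of 15 | C/C=C/[C@@]1([O-])C=C(C)C[C@@H](OCOC)[C@@H]1/C=C/OCc1ccc(OC)cc1.[K+] | intermediate
17 | potassium C2–C3 enolate of 18 | [O-]C1=C[C@H](C)[C@@H](OCc2ccc(OC)cc2)/C=C/[C@H](OCOC)C/C(C)=C\1.[K+] | intermediate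
18 | (2Z,6E,5R,8R,9S)-8-[(4-methoxybenzyl)oxy]-5-(methoxymethoxy)-3,9-dimethylcyclodeca-2,6-dien-1-one | C1[C@H](C)[C@@H](OCc2ccc(OC)cc2)/C=C/[C@H](OCOC)C/C(C)=C\C1=O | intermediate
19 | (2Z,6E,5R,8R,9S)-8-hydroxy-5-(methoxymethoxy)-3,9-dimethylcyclodeca-2,6-dien-1-one | C1[C@H](C)[C@@H](O)/C=C/[C@H](OCOC)C/C(C)=C\C1=O | intermediate
20 | prop-2-enenitrile | C=CC#N | starting material
21 | 3-(phenylselanyl)propanenitrile | N#CCC[Se]c1ccccc1 | intermediate
22 | methyl 3-(phenylselanyl)propanimidate hydrochloride | COC(=[NH2+])CC[Se]c1ccccc1.[Cl-] | intermediate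
23 | (3,3,3-trimethoxypropyl)(phenyl)selane | COC(OC)(OC)CC[Se]c1ccccc1 | intermediate
24 | ketene acetal of 19: 8-{[1-methoxy-3-(phenylselanyl)prop-1-en-1-yl]oxy} derivative | C1[C@H](C)[C@@H](OC(OC)=CC[Se]c2ccccc2)/C=C/[C@H](OCOC)C/C(C)=C\C1=O | intermediate
25 | methyl 2-[(4S,7S,8R)-ring A with C2 ketone, Z-C1=C10, E-C5=C6 and 8-(methoxymethoxy), attached at C7]-3-(phenylselanyl)propanoate (C11 epimers) | [C@H]1(C(C[Se]c2ccccc2)C(=O)OC)[C@H](OCOC)C/C(C)=C\C(=O)C[C@H](C)/C=C/1 | intermediate
26 | selenoxide of 25 | [C@H]1(C(C[Se](=O)c2ccccc2)C(=O)OC)[C@H](OCOC)C/C(C)=C\C(=O)C[C@H](C)/C=C/1 | intermediate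
27 | methyl 2-[(4S,7S,8R)-ring A with C2 ketone, Z-C1=C10, E-C5=C6 and 8-(methoxymethoxy), attached at C7]prop-2-enoate | [C@H]1(C(=C)C(=O)OC)[C@H](OCOC)C/C(C)=C\C(=O)C[C@H](C)/C=C/1 | intermediate
28 | methyl 2-[(4S,7S,8R)-ring A with C2 ketone, Z-C1=C10, E-C5=C6 and 8-hydroxy, attached at C7]prop-2-enoate | [C@H]1(C(=C)C(=O)OC)[C@H](O)C/C(C)=C\C(=O)C[C@H](C)/C=C/1 | intermediate
29 | (4S,7S,8R)-8,12-olide of ring A with C2 ketone, Z-C1=C10, E-C5=C6 and C11=C13 methylene | C=C1C(=O)O[C@@H]2C/C(C)=C\C(=O)C[C@H](C)/C=C/[C@@H]12 | intermediate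
30 | (4S,5R,6R,7R,8R)-5,6-dihydroxy-8,12-olide of ring A with C2 ketone, Z-C1=C10 and C11=C13 methylene | C=C1C(=O)O[C@@H]2C/C(C)=C\C(=O)C[C@H](C)[C@@H](O)[C@H](O)[C@@H]12 | intermediate
31 | (E)-2-methylbut-2-enoic acid (tiglic acid) | C/C=C(\C)C(=O)O | starting material
32 | (E)-2-methylbut-2-en-1-ol | C/C=C(\C)CO | intermediate
33 | [(2S,3S)-2,3-dimethyloxiran-2-yl]methanol | OC[C@]1(C)O[C@H]1C | intermediate
34 | (2R,3S)-2,3-dimethyloxirane-2-carboxylic acid | O=C(O)[C@]1(C)O[C@H]1C | intermediate
35 | (2R,3S)-2,3-dimethyloxirane-2-carboxylic 2,4,6-trichlorobenzoic anhydride | O=C(OC(=O)c1c(Cl)cc(Cl)cc1Cl)[C@]1(C)O[C@H]1C | intermediate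
36 | CNP0227299.3 | C=C1C(=O)O[C@@H]2C/C(C)=C\C(=O)C[C@H](C)[C@@H](OC(=O)[C@]3(C)O[C@H]3C)[C@H](O)[C@@H]12 | target

## Step count and least certain steps

Total step count: 22. Longest linear sequence: 16 steps (steps 1, 3–12, 15–18 and 22).

Step 11 (key step). What may go wrong: the product enolate equilibrates to the extended dienolate and expels O8, or the rearrangement runs through a boat or an axial-C8 chair and scrambles C4/C5 or the C6=C7 geometry. Fallback: a neutral siloxy-Cope rearrangement. It sets out from 15, which is silylated (N-(trimethylsilyl)imidazole) to the trimethylsilyl ether F1. F1 is heated in toluene in a sealed tube (about 180–200 °C) to the silyl dienol ether F2, and methanolysis (K2CO3, MeOH, 0 °C) returns the route at 18. No enolate is present while O8 could leave.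

Step 3. What may go wrong: poor enantiofacial discrimination with a β-acyloxy enal, or carbonyl addition of the silyl dienol ether instead of cycloaddition. Fallback: covalent resolution instead of asymmetric catalysis. It sets out from 3, which is acylated with (S)-2-methoxy-2-phenylacetyl chloride to (E)-3-oxoprop-1-en-1-yl (S)-2-methoxy-2-phenylacetate F3. Uncatalysed cycloaddition with 2 (PhMe, 60–80 °C) gives the wanted adduct F4 and its ring-diastereomer F5, which are separated. Takai olefination of F4 gives the vinyl iodide F6, and methanolysis (K2CO3, MeOH) returns the route at 7.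

Step 15. What may go wrong: Cope rearrangement of the C1=C10/C6=C7 1,5-diene at the temperature needed, transannular ketalization of O5 onto C2 under the acidic orthoester conditions, or loss of E selectivity. Fallback: an ester-enolate (Ireland–Claisen) rearrangement at or below room temperature. It sets out from 19, which is esterified (DCC, DMAP) with 3-(pyrrolidin-1-yl)propanoic acid to the ester F7. Enolization and silylation in one flask (LiN(SiMe3)2 in excess, Me3SiCl, THF, −78 °C → rt; the ketone is carried as its silyl dienol ether and freed on work-up) give the rearranged amino acid F8. Exhaustive methylation (MeI, K2CO3, DMF) gives the quaternary ammonium ester iodide F9, which eliminates 1-methylpyrrolidine and returns the route at 27.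

Step 22. What may go wrong: acylation at O6 or at both oxygens, or base-induced migration of the ester or of the lactone to O6. Fallback: activation of the diol instead of the acid. It sets out from 30, which is converted (Bu2SnO, PhMe, reflux, water removed) into the dibutylstannylene acetal F10. F10 is acylated at low temperature with the symmetrical anhydride F11 of acid 34 (made from 34 with DCC); KF work-up returns the route at 36.

Step 7. What may go wrong: slow coupling at the hindered vinyl iodide, with erosion of the E geometry or loss of the silyl ether at 80 °C. Fallback: oxidative coupling of a vinylboron compound at room temperature. It sets out from 8, which is converted by Miyaura borylation (PdCl2(dppf), bis(pinacolato)diboron, KOPh, PhMe, 50 °C) into the (E)-alkenyl pinacol boronate F12. Chan–Lam coupling of F12 with 4-methoxybenzyl alcohol (Cu(OAc)2, Et3N, 4 Å MS, air, rt) returns the route at 9.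

## Further compounds

F1 | step 11 | trimethylsilyl ether of 15 | C/C=C/[C@@]1(O[Si](C)(C)C)C=C(C)C[C@@H](OCOC)[C@@H]1/C=C/OCc1ccc(OC)cc1
F2 | step 11 | trimethylsilyl C2–C3 dienol ether of 18 | C[Si](C)(C)OC1=C[C@H](C)[C@@H](OCc2ccc(OC)cc2)/C=C/[C@H](OCOC)C/C(C)=C\1
F3 | step 3 | (E)-3-oxoprop-1-en-1-yl (S)-2-methoxy-2-phenylacetate | O=C/C=C/OC(=O)[C@@H](OC)c1ccccc1
F4 | step 3 | (1R,5R,6S)-5-[(tert-butyldimethylsilyl)oxy]-6-formyl-3-methylcyclohex-3-en-1-yl (S)-2-methoxy-2-phenylacetate | [C@@H]1(O[Si](C)(C)C(C)(C)C)C=C(C)C[C@@H](OC(=O)[C@@H](OC)c2ccccc2)[C@@H]1C=O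
F5 | step 3 | (1S,5S,6R)-5-[(tert-butyldimethylsilyl)oxy]-6-formyl-3-methylcyclohex-3-en-1-yl (S)-2-methoxy-2-phenylacetate | [C@H]1(O[Si](C)(C)C(C)(C)C)C=C(C)C[C@H](OC(=O)[C@@H](OC)c2ccccc2)[C@H]1C=O
F6 | step 3 | (1R,5R,6S)-5-[(tert-butyldimethylsilyl)oxy]-6-[(E)-2-iodoethenyl]-3-methylcyclohex-3-en-1-yl (S)-2-methoxy-2-phenylacetate | [C@@H]1(O[Si](C)(C)C(C)(C)C)C=C(C)C[C@@H](OC(=O)[C@@H](OC)c2ccccc2)[C@@H]1/C=C/I
F7 | step 15 | 3-(pyrrolidin-1-yl)propanoate ester of 19 at O5 | C1[C@H](C)[C@@H](OC(=O)CCN2CCCC2)/C=C/[C@H](OCOC)C/C(C)=C\C1=O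
F8 | step 15 | 2-[(4S,7S,8R)-ring A with C2 ketone, Z-C1=C10, E-C5=C6 and 8-(methoxymethoxy), attached at C7]-3-(pyrrolidin-1-yl)propanoic acid | [C@H]1(C(CN2CCCC2)C(=O)O)[C@H](OCOC)C/C(C)=C\C(=O)C[C@H](C)/C=C/1
F9 | step 15 | N-methylpyrrolidinium iodide of the methyl ester of F8 | [C@H]1(C(C[N+]2(C)CCCC2)C(=O)OC)[C@H](OCOC)C/C(C)=C\C(=O)C[C@H](C)/C=C/1.[I-]
F10 | step 22 | 5,6-O-dibutylstannylene acetal of 30 | C=C1C(=O)O[C@@H]2C/C(C)=C\C(=O)C[C@H](C)[C@H]3O[Sn](CCCC)(CCCC)O[C@@H]3[C@@H]12
F11 | step 22 | (2R,3S)-2,3-dimethyloxirane-2-carboxylic anhydride | O=C(OC(=O)[C@]1(C)O[C@H]1C)[C@]1(C)O[C@H]1C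
F12 | step 7 | (E)-alkenyl pinacol boronate from 8 | [C@@H]1(O[Si](C)(C)C(C)(C)C)C=C(C)C[C@@H](OCOC)[C@@H]1/C=C/B1OC(C)(C)C(C)(C)O1
A1 | alternative 1 | protected bicyclic methylene lactone (C2 OTES, C5 OPMB, C6 OTBS) | C=C1C(=O)O[C@@H]2C/C(C)=C\[C@H](O[Si](CC)(CC)CC)C[C@H](C)[C@@H](OCc3ccc(OC)cc3)[C@H](O[Si](C)(C)C(C)(C)C)[C@@H]12
A2 | alternative 1 | open-chain C8 aldehyde with methyl 2-(bromomethyl)alk-2-enoate terminus | O=CC/C(C)=C\[C@H](O[Si](CC)(CC)CC)C[C@H](C)[C@@H](OCc1ccc(OC)cc1)[C@H](O[Si](C)(C)C(C)(C)C)C=C(CBr)C(=O)OC
A3 | alternative 2 | ring A 5,6-diol fused to the lactone without methylene (C2 OTBS) | C1C(=O)O[C@@H]2C/C(C)=C\[C@H](O[Si](C)(C)C(C)(C)C)C[C@H](C)[C@@H](O)[C@H](O)[C@@H]12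
A4 | alternative 2 | lactone dialdehyde (C5 and C6 aldehydes, C2 OTBS) | C1C(=O)O[C@H](C/C(C)=C\[C@H](O[Si](C)(C)C(C)(C)C)C[C@H](C)C=O)[C@H]1C=O
A5 | alternative 3 | ring A 3-carbomethoxy-2-ketone with Z-C1=C10 and E-C5=C6 fused to the lactone | C1C(=O)O[C@@H]2C/C(C)=C\C(=O)[C@@H](C(=O)OC)[C@H](C)/C=C/[C@@H]12
A6 | alternative 3 | lactone with C4 allylic methyl carbonate arm and β-keto ester chain | C1C(=O)O[C@H](C/C(C)=C\C(=O)CC(=O)OC)[C@H]1/C=C/C(C)OC(=O)OC
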